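A ratio of two drains on one tank started the quarrel over these flasks. Substrate, fed in portions, leaves by two routes: on the catalyst it becomes intermediate, which then takes up partner on the catalyst to give target, or it meets partner directly and gives uncatalysed product.

| setting | dusk | winter | larch | elm | maple | ash |
|---|---|---|---|---|---|---|
| substrate | 0.091 M (in portions, 3) | 0.091 M (in portions, 3) | 0.091 M (in portions, 3) | 0.091 M (in portions, 3) | 0.091 M (in portions, 3) | 0.091 M (in portions, 3) |
| partner | 0.026 M | 0.63 M | 0.0300 M | 0.100 M | 0.250 M | 0.800 M |
| catalyst | 4.5 mM | 4.5 mM | 4.5 mM | 4.5 mM | 4.5 mM | 4.5 mM |
| remark | run made earlier; portions every 40 min | run made earlier; portions every 40 min | the portions of substrate follow each other after 40 min, the first at the start | the portions of substrate follow each other after 40 min, the first at the start | the portions of substrate follow each other after 40 min, the first at the start | the portions of substrate follow each other after 40 min, the first at the start |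
| time |  |  | 25 h | 25 h | 25 h | 25 h |

| run | time / h | target / % | substrate / % |
|---|---|---|---|
| dusk | 4.00 | 2.5 | 46.8 |
| dusk | 8.00 | 8.6 | 22.0 |
| dusk | 10.0 | 11.1 | 16.6 |
| dusk | 15.0 | 13.8 | 11.9 |
| dusk | 20.0 | 17.7 | 8.4 |
| winter | 4.00 | 20.8 | 8.5 |
| winter | 8.00 | 26.9 | 1.0 |
| winter | 10.0 | 26.3 | 0 |
| winter | 15.0 | 27.0 | 0.4 |
| winter | 20.0 | 27.8 | 0.1 |

(scatter of a reading: 0.5 percentage points)

- steps thought possible: substrate + catalyst <-> catalyst + intermediate; partner + catalyst + intermediate -> catalyst + target; substrate + partner -> uncatalysed product
- "hardly changes" means that all values lie within two and a half points (for a concentration: within two and a half percent of the largest)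

1. amount of target at the end, in percent of the substrate charged for larch, elm, maple, ash, in this order
2. the course of these numbers from the first flask to the last (falls all the way / rises, then falls / rises all the way / hardly changes / falls, then rises)

The first chemist watched the substrate. He took each route to drain it at a rate proportional to the substrate present, with partner held steady and no way back counted, so that time cancels in the integral and the share passing through the catalyst is a plain ratio: E/(E + partner concentration). Winter's target lies flat at a mean of 27.0 % from 8.00 h on. Taking partner midway between its start and full use of the substrate charge, 0.585 M, he read E as 0.216 M, the even-split concentration, the partner concentration at which both routes take substrate equally. With the same midway partner, his ratio gave 79.9 % for elm, 51.4 % for maple and 22.3 % for ash, a row that falls as partner grows.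

The second chemist watched the partner. Each target and each uncatalysed product costs one partner, so in larch, where partner is the limiting reagent, the two together cannot pass 33.0 % of the substrate charged. The same count on the dusk readings, with 8.4 % of substrate left at 20.0 h, puts about 63.0 % or more in intermediate, within the scatter of that reading. Dusk's target was still climbing there, from 13.8 % to 17.7 %, while winter's lay flat. So she held that flasks thin in partner are slow and that the row should rise first.

My own reckoning takes the ratio where partner is rich, 51.4 % for maple and 22.3 % for ash, keeps elm under 79.9 % and larch under 33.0 %, and so expects a rise, then a fall.

The forecast, on the second chemist's side, gives 22.5 %, 43 %, 47 % and 23.5 %, rises, then falls, holding for elm that “capture is slow and unfinished at 25 h”.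

The flasks give 21.0 %, 53.1 %, 48.6 % and 22.2 %: rises, then falls.

    substrate + catalyst ⇌ catalyst + intermediate (K = 7.90, k = 49.0 /M/h)
    partner + catalyst + intermediate → catalyst + target (k = 380 /M²/h)
    substrate + partner → uncatalysed product (k = 1.00 /M/h)

Elm gives 53.1 % where the ratio said 79.9 %, so the first chemist loses there, but from the turn at 0.14 M of partner upward the row falls as he argued: the ratio's 51.4 % against 48.6 % for maple and 22.3 % against 22.2 % for ash, with substrate down to 0.0414 % and 0 %. In larch, the forward passage of substrate to intermediate has a half-life of 3.1 h at the charged concentrations, while capture of intermediate has a half-life of 18 h at 3.33 h, longer, and at 25.0 h intermediate still stands at 61.4 %.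

All runs stem from a simulated flask on assumed constants; the scatter is artificial.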